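**Retrosynthetic overview**

- The target is 2-(4-hydroxy-3-methoxyphenyl)-5-(3-hydroxypropyl)-7-methoxy-1-benzofuran-3-carbaldehyde and has no stereocentre. The C3 formyl group is traced back to a Vilsmeier formylation, the C7 methyl ether to O-methylation of a benzofuran-7-ol, and the two free hydroxyl groups to a silyl ether and a benzyl ether.
- The strategy rests on the C5–C6 bond of the benzo ring. C5 (chain-bearing) is the distal alkyne carbon of a 3-alkynyl group and C6 (the CH next to the oxygenated C7) is the methyl carbon of a 2-acetyl group on a furan. The acetyl carbonyl becomes C7–OH and the proximal alkyne carbon becomes C4–H.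
- The 2-acetyl-3-alkynyl-5-arylfuran is assembled on 3-bromofuran: C2 lithiation and acetylation, Sonogashira coupling at C3, then palladium-catalysed C5–H arylation.
- Ring order: the furan ring and the guaiacyl ring are bought; the benzene ring of the benzofuran is built onto the furan in the key step.

Key step: step 5

Remark on the chemistry: the primary alcohol is carried as its tert-butyldiphenylsilyl ether, not as a tert-butyldimethylsilyl ether. POCl3/DMF turns tert-butyldimethylsilyl ethers into formates, whereas the bulkier silyl ether should pass the formylation unchanged. The phenol stays as its benzyl ether.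

**Route**

Step 1
Reactants: 1 3-bromofuran; 2 N-methoxy-N-methylacetamide
Product: 5 1-(3-bromofuran-2-yl)ethan-1-one, via 3-bromo-2-lithiofuran 3 (not isolated), via lithium hemiaminal adduct 4 (not isolated)
Conditions: LiN(iPr)2 (1.05 equiv), THF, −78 °C; then 2, −78 → −20 °C; then 1 M HCl
Reagents that add atoms: none
Why: Directed lithiation removes the C2 proton, which is acidified by both the ring oxygen and the neighbouring bromine, and the furyllithium is acylated once by the Weinreb amide because the chelated tetrahedral adduct survives until the acid quench.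

Step 2
Reactants: 6 pent-4-yn-1-ol
Product: 7 tert-butyl(pent-4-yn-1-yloxy)diphenylsilane
Conditions: TBDPSCl, imidazole, CH2Cl2, 0 °C → rt
Reagents that add atoms: tert-butyl(chloro)diphenylsilane (TBDPSCl), CC(C)(C)[Si](Cl)(c1ccccc1)c1ccccc1
Why: Imidazole-promoted O-silylation of a primary alcohol is routine and leaves the terminal alkyne untouched.

Step 3
Reactants: 5 1-(3-bromofuran-2-yl)ethan-1-one; 7 tert-butyl(pent-4-yn-1-yloxy)diphenylsilane
Product: 8 1-(3-{5-[(tert-butyldiphenylsilyl)oxy]pent-1-yn-1-yl}furan-2-yl)ethan-1-one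
Conditions: PdCl2(PPh3)2 (3 mol%), CuI (5 mol%), Et3N, THF, 50 °C, degassed
Reagents that add atoms: none
Why: Sonogashira coupling; the ortho acetyl group activates the only C–Br bond for oxidative addition to zerovalent palladium, and the copper acetylide of 7 transmetalates under amine conditions that do not enolize the ketone.

Step 4
Reactants: 8 1-(3-{5-[(tert-butyldiphenylsilyl)oxy]pent-1-yn-1-yl}furan-2-yl)ethan-1-one; 9 1-(benzyloxy)-4-bromo-2-methoxybenzene
Product: 10 1-{5-[4-(benzyloxy)-3-methoxyphenyl]-3-{5-[(tert-butyldiphenylsilyl)oxy]pent-1-yn-1-yl}furan-2-yl}ethan-1-one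
Conditions: Pd(OAc)2 (5 mol%), PCy3·HBF4 (10 mol%), PivOH (30 mol%), K2CO3 (1.5 equiv), DMA, 100 °C
Reagents that add atoms: none
Why: Palladium-catalysed direct C–H arylation by pivalate-assisted concerted metalation–deprotonation should take place at C5, the only free α-position and the most acidic C–H of a 2-acylfuran, and the carbonate/pivalate base is too weak to enolize the methyl ketone to a useful extent.

Step 5
Reactants: 10 1-{5-[4-(benzyloxy)-3-methoxyphenyl]-3-{5-[(tert-butyldiphenylsilyl)oxy]pent-1-yn-1-yl}furan-2-yl}ethan-1-one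
Product: 13 2-[4-(benzyloxy)-3-methoxyphenyl]-5-{3-[(tert-butyldiphenylsilyl)oxy]propyl}-1-benzofuran-7-ol, via potassium enolate 11 (not isolated), via potassium benzofuran-7-olate 12 (not isolated)
Conditions: KN(SiMe3)2 (2.0 equiv), toluene, −78 °C → 80 °C; then 1 M HCl, 0 °C
Reagents that add atoms: none
Why: KN(SiMe3)2 deprotonates the acetyl methyl group, and on warming the potassium enolate 11 adds through its methyl-derived carbon to the distal alkyne carbon (the future C5), which forms the C5–C6 bond and closes the benzene ring in a 6-endo-dig mode. The vinyl anion at the future C4 is protonated by HN(SiMe3)2, and the resulting cyclohexadienone is deprotonated at C6 to the aromatic potassium benzofuran-7-olate 12, which the acid quench converts into phenol 13. The closest known reaction is the base-mediated benzannulation of ortho-alkynylaryl methyl ketones to 3-substituted 1-naphthols, applied here with a furan in place of the benzene ring. No stereocentre is formed. The step needs carbon attack at the distal alkyne carbon in preference to 5-exo closure and to attack through the enolate oxygen: a 5-exo closure would fuse a second five-membered ring with an exocyclic alkylidene onto the furan and is more strained than the six-membered closure, and only the 6-endo carbon adduct can drain into an aromatic phenoxide. The benzyl ether, the silyl ether and the aryl methyl ether offer no proton that the amide base should remove under these conditions.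

Step 6
Reactants: 13 2-[4-(benzyloxy)-3-methoxyphenyl]-5-{3-[(tert-butyldiphenylsilyl)oxy]propyl}-1-benzofuran-7-ol
Product: 14 2-[4-(benzyloxy)-3-methoxyphenyl]-5-{3-[(tert-butyldiphenylsilyl)oxy]propyl}-7-methoxy-1-benzofuran
Conditions: MeI, K2CO3, acetone, 50 °C
Reagents that add atoms: iodomethane, CI
Why: Williamson O-methylation of the only free phenol; the benzyl and silyl ethers are inert to carbonate and iodomethane.

Step 7
Reactants: 14 2-[4-(benzyloxy)-3-methoxyphenyl]-5-{3-[(tert-butyldiphenylsilyl)oxy]propyl}-7-methoxy-1-benzofuran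
Product: 16 2-[4-(benzyloxy)-3-methoxyphenyl]-5-{3-[(tert-butyldiphenylsilyl)oxy]propyl}-7-methoxy-1-benzofuran-3-carbaldehyde, via iminium chloride 15 (not isolated)
Conditions: POCl3 (3 equiv), DMF, 0 °C → 70 °C; then ice/H2O
Reagents that add atoms: N,N-dimethylformamide, CN(C)C=O; water, O
Why: Vilsmeier–Haack formylation should go to C3, the β-carbon of the benzofuran enol ether and the position conjugated with the electron-rich 2-aryl group, which is more nucleophilic than the alkoxy-substituted benzene carbons, and the hindered silyl ether is expected to resist the chloroiminium reagent.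

Step 8
Reactants: 16 2-[4-(benzyloxy)-3-methoxyphenyl]-5-{3-[(tert-butyldiphenylsilyl)oxy]propyl}-7-methoxy-1-benzofuran-3-carbaldehyde
Product: 17 2-[4-(benzyloxy)-3-methoxyphenyl]-5-(3-hydroxypropyl)-7-methoxy-1-benzofuran-3-carbaldehyde
Conditions: Bu4NF, AcOH (1:1), THF, 0 °C → rt
Reagents that add atoms: none
Why: Fluoride-mediated desilylation driven by the Si–F bond; the acetic acid buffer keeps the medium from becoming basic, so the aldehyde and the benzyl ether should be untouched.

Step 9
Reactants: 17 2-[4-(benzyloxy)-3-methoxyphenyl]-5-(3-hydroxypropyl)-7-methoxy-1-benzofuran-3-carbaldehyde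
Product: 18 2-(4-hydroxy-3-methoxyphenyl)-5-(3-hydroxypropyl)-7-methoxy-1-benzofuran-3-carbaldehyde (target)
Conditions: BCl3 (4 equiv), pentamethylbenzene (3 equiv), CH2Cl2, −78 °C; then aq MeOH
Reagents that add atoms: none
Why: Lewis-acid debenzylation of the aryl benzyl ether with pentamethylbenzene as a non-basic benzyl cation scavenger should proceed at −78 °C without touching the aryl methyl ethers or the aldehyde (which hydrogenolysis could reduce), and the primary alcohol is only masked as a borate that the aqueous methanol quench hydrolyses.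

**Compound list**

1 | 3-bromofuran | Brc1ccoc1 | starting material
2 | N-methoxy-N-methylacetamide | CON(C)C(C)=O | starting material
3 | 3-bromo-2-lithiofuran | [Li]c1occc1Br | intermediate (not isolated)
4 | lithium 1-(3-bromofuran-2-yl)-1-[methoxy(methyl)amino]ethan-1-olate | [Li+].CON(C)C(C)([O-])c1occc1Br | intermediate (not isolated)
5 | 1-(3-bromofuran-2-yl)ethan-1-one | CC(=O)c1occc1Br | intermediate
6 | pent-4-yn-1-ol | C#CCCCO | starting material
7 | tert-butyl(pent-4-yn-1-yloxy)diphenylsilane | C#CCCCO[Si](c1ccccc1)(c1ccccc1)C(C)(C)C | intermediate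
8 | 1-(3-{5-[(tert-butyldiphenylsilyl)oxy]pent-1-yn-1-yl}furan-2-yl)ethan-1-one | CC(=O)c1occc1C#CCCCO[Si](c1ccccc1)(c1ccccc1)C(C)(C)C | intermediate
9 | 1-(benzyloxy)-4-bromo-2-methoxybenzene | COc1cc(Br)ccc1OCc1ccccc1 | starting material
10 | 1-{5-[4-(benzyloxy)-3-methoxyphenyl]-3-{5-[(tert-butyldiphenylsilyl)oxy]pent-1-yn-1-yl}furan-2-yl}ethan-1-one | CC(=O)c1oc(-c2ccc(OCc3ccccc3)c(OC)c2)cc1C#CCCCO[Si](c1ccccc1)(c1ccccc1)C(C)(C)C | intermediate
11 | potassium enolate of 10 (potassium 1-{5-[4-(benzyloxy)-3-methoxyphenyl]-3-{5-[(tert-butyldiphenylsilyl)oxy]pent-1-yn-1-yl}furan-2-yl}ethen-1-olate) | [K+].C=C([O-])c1oc(-c2ccc(OCc3ccccc3)c(OC)c2)cc1C#CCCCO[Si](c1ccccc1)(c1ccccc1)C(C)(C)C | intermediate (not isolated)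
12 | potassium 2-[4-(benzyloxy)-3-methoxyphenyl]-5-{3-[(tert-butyldiphenylsilyl)oxy]propyl}-1-benzofuran-7-olate | [K+].[O-]c1cc(CCCO[Si](c2ccccc2)(c2ccccc2)C(C)(C)C)cc2cc(-c3ccc(OCc4ccccc4)c(OC)c3)oc12 | intermediate (not isolated)
13 | 2-[4-(benzyloxy)-3-methoxyphenyl]-5-{3-[(tert-butyldiphenylsilyl)oxy]propyl}-1-benzofuran-7-ol | Oc1cc(CCCO[Si](c2ccccc2)(c2ccccc2)C(C)(C)C)cc2cc(-c3ccc(OCc4ccccc4)c(OC)c3)oc12 | intermediate
14 | 2-[4-(benzyloxy)-3-methoxyphenyl]-5-{3-[(tert-butyldiphenylsilyl)oxy]propyl}-7-methoxy-1-benzofuran | COc1cc(CCCO[Si](c2ccccc2)(c2ccccc2)C(C)(C)C)cc2cc(-c3ccc(OCc4ccccc4)c(OC)c3)oc12 | intermediate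
15 | N-({2-[4-(benzyloxy)-3-methoxyphenyl]-5-{3-[(tert-butyldiphenylsilyl)oxy]propyl}-7-methoxy-1-benzofuran-3-yl}methylidene)-N-methylmethanaminium chloride | [Cl-].C[N+](C)=Cc1c(-c2ccc(OCc3ccccc3)c(OC)c2)oc2c(OC)cc(CCCO[Si](c3ccccc3)(c3ccccc3)C(C)(C)C)cc12 | intermediate (not isolated)
16 | 2-[4-(benzyloxy)-3-methoxyphenyl]-5-{3-[(tert-butyldiphenylsilyl)oxy]propyl}-7-methoxy-1-benzofuran-3-carbaldehyde | COc1cc(CCCO[Si](c2ccccc2)(c2ccccc2)C(C)(C)C)cc2c(C=O)c(-c3ccc(OCc4ccccc4)c(OC)c3)oc12 | intermediate
17 | 2-[4-(benzyloxy)-3-methoxyphenyl]-5-(3-hydroxypropyl)-7-methoxy-1-benzofuran-3-carbaldehyde | COc1cc(CCCO)cc2c(C=O)c(-c3ccc(OCc4ccccc4)c(OC)c3)oc12 | intermediate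
18 | 2-(4-hydroxy-3-methoxyphenyl)-5-(3-hydroxypropyl)-7-methoxy-1-benzofuran-3-carbaldehyde | COc1cc(-c2oc3c(OC)cc(CCCO)cc3c2C=O)ccc1O | target

**Step count**

Total steps: 9. Longest linear sequence: 8 steps (steps 1 and 3 to 9 from 3-bromofuran; equally steps 2 and 3 to 9 from pent-4-yn-1-ol).

**Steps most likely to fail**

Step 5 (key carbocyclization). The enolate may close in the 5-exo mode or through oxygen, the alkyne may isomerize to an allene at its propargylic CH2 under the hot basic conditions, or intermolecular condensation may outrun ring closure. The fallback replaces the anionic closure by electrophilic alkyne activation under neutral conditions. It sets out from 10, which with TBSOTf and Et3N in CH2Cl2 at 0 °C should give the silyl enol ether {1-[5-(4-(benzyloxy)-3-methoxyphenyl)-3-{5-[(tert-butyldiphenylsilyl)oxy]pent-1-yn-1-yl}furan-2-yl]ethenyloxy}(tert-butyl)dimethylsilane F1. Treatment with catalytic W(CO)5(THF) (zerovalent tungsten, generated from W(CO)6 by irradiation in THF) at rt should complex the alkyne, induce 6-endo attack of the enol ether carbon, and after proton loss and protodemetalation give the aryl silyl ether tert-butyl({2-[4-(benzyloxy)-3-methoxyphenyl]-5-{3-[(tert-butyldiphenylsilyl)oxy]propyl}-1-benzofuran-7-yl}oxy)dimethylsilane F2. K2CO3 in MeOH at rt should then cleave the aryl silyl ether selectively in the presence of the alkyl silyl ether, and the route is rejoined at 13.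

Step 4 (C5–H arylation). The arylpalladium bromide may add across the alkyne, or divalent palladium may trigger attack of the carbonyl oxygen on the alkyne, faster than the C–H cleavage; oxidative addition of the electron-rich bromide may also be sluggish. The fallback installs the aryl group by cross-coupling at a C–Br bond before the alkyne is present. It sets out from 5, which with NBS in DMF at rt should brominate at the free α-position to give 1-(3,5-dibromofuran-2-yl)ethan-1-one F3. Suzuki–Miyaura coupling with commercial [4-(benzyloxy)-3-methoxyphenyl]boronic acid (Pd(PPh3)4, Na2CO3, dioxane/H2O, 70 °C) should occur first at the α C5–Br bond and give 1-{5-[4-(benzyloxy)-3-methoxyphenyl]-3-bromofuran-2-yl}ethan-1-one F4. Sonogashira coupling of F4 with 7 under the conditions of step 3 returns to the route at 10.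

Step 7 (Vilsmeier formylation). Formylation may compete at the methoxy-activated C4 and C6 positions or on the guaiacyl ring, and the hydrogen chloride formed may strip the silyl ether, after which the freed alcohol would be O-formylated. The fallback changes the approach to halogenation and lithiation. It sets out from 14, which with NBS in MeCN at 0 °C should give 2-[4-(benzyloxy)-3-methoxyphenyl]-3-bromo-5-{3-[(tert-butyldiphenylsilyl)oxy]propyl}-7-methoxy-1-benzofuran F5. Bromine–lithium exchange with n-BuLi in THF at −78 °C should give the 3-lithio-2-[4-(benzyloxy)-3-methoxyphenyl]-5-{3-[(tert-butyldiphenylsilyl)oxy]propyl}-7-methoxy-1-benzofuran F6, which is quenched with DMF and then dilute HCl, and the route is rejoined at 16.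

**Further compounds**

F1 | step 5 | {1-[5-(4-(benzyloxy)-3-methoxyphenyl)-3-{5-[(tert-butyldiphenylsilyl)oxy]pent-1-yn-1-yl}furan-2-yl]ethenyloxy}(tert-butyl)dimethylsilane | C=C(O[Si](C)(C)C(C)(C)C)c1oc(-c2ccc(OCc3ccccc3)c(OC)c2)cc1C#CCCCO[Si](c1ccccc1)(c1ccccc1)C(C)(C)C
F2 | step 5 | tert-butyl({2-[4-(benzyloxy)-3-methoxyphenyl]-5-{3-[(tert-butyldiphenylsilyl)oxy]propyl}-1-benzofuran-7-yl}oxy)dimethylsilane | CC(C)(C)[Si](C)(C)Oc1cc(CCCO[Si](c2ccccc2)(c2ccccc2)C(C)(C)C)cc2cc(-c3ccc(OCc4ccccc4)c(OC)c3)oc12
F3 | step 4 | 1-(3,5-dibromofuran-2-yl)ethan-1-one | CC(=O)c1oc(Br)cc1Br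
F4 | step 4 | 1-{5-[4-(benzyloxy)-3-methoxyphenyl]-3-bromofuran-2-yl}ethan-1-one | CC(=O)c1oc(-c2ccc(OCc3ccccc3)c(OC)c2)cc1Br
F5 | step 7 | 2-[4-(benzyloxy)-3-methoxyphenyl]-3-bromo-5-{3-[(tert-butyldiphenylsilyl)oxy]propyl}-7-methoxy-1-benzofuran | COc1cc(CCCO[Si](c2ccccc2)(c2ccccc2)C(C)(C)C)cc2c(Br)c(-c3ccc(OCc4ccccc4)c(OC)c3)oc12
F6 | step 7 | 3-lithio-2-[4-(benzyloxy)-3-methoxyphenyl]-5-{3-[(tert-butyldiphenylsilyl)oxy]propyl}-7-methoxy-1-benzofuran | [Li]c1c(-c2ccc(OCc3ccccc3)c(OC)c2)oc2c(OC)cc(CCCO[Si](c3ccccc3)(c3ccccc3)C(C)(C)C)cc12
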